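**Plan**

- Numbering: ring C1 (methyl-bearing alkene carbon), C2 (alkene CH), C3, C4, C5 (CH–CH3), C6 (quaternary); chain C7–C15 from C6 to sulfur.
- Retrosynthesis: cut the guanidine C–N bond and S–C15, then C14–C15 with C13–CH3, C10–C11, C9–CH3 with C8–C9 (alkyne methylalumination and coupling), and last the ring bonds C3–C4 and C5–C6.
- Enabling feature: the six-membered ring has its only alkene at C1=C2 and both stereocentres on the C5–C6 bond, so it is the [4+2] adduct of a C6=C1–C2=C3 diene and a C4=C5 dienophile, with the C5 methyl carried as a formyl group.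
- Forward: a six-membered lactone gives the ring-locked (Z)-diene; the Diels–Alder reaction closes the cyclohexene (the only ring); formyl becomes methyl; the chain grows from C9 to C15 by two methylalumination cycles joined by a Negishi coupling; then sulfone and guanidine.
- Stereochemistry: C5 from the chiral oxazaborolidinium catalyst (face of acrolein); C6 relative to C5 from endo addition to the Z-diene; both E alkenes from syn methylalumination.

Key step: step 7

Assumption: the sense of induction is assigned from the formyl C–H···O binding model for enals on B-aryl oxazaborolidinium ions; both catalyst antipodes are equally accessible, so an opposite sense found in practice would be corrected by using the catalyst from (S)-diphenylprolinol with nothing else changed.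

**Route**

Step 1
Reactants: 1 ethyl 2-methyl-3-oxobutanoate; 2 formaldehyde
Product: 4 4-hydroxy-3-methyl-5,6-dihydro-2H-pyran-2-one, via ethyl 5-hydroxy-2-methyl-3-oxopentanoate 3 (not isolated)
Conditions: NaH, then n-BuLi, THF, 0 °C; CH2O gas (from cracked paraformaldehyde), −78 to 0 °C; then 1 M NaOH, rt; HCl to pH 1
Reagents that add atoms: none
Why: The acetoacetate dianion reacts at its terminal carbon in an aldol addition to formaldehyde, and saponification followed by acidification closes the delta-hydroxy beta-keto acid to the six-membered enol lactone, the standard entry to 4-hydroxy-5,6-dihydropyran-2-ones.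

Step 2
Reactants: 4 4-hydroxy-3-methyl-5,6-dihydro-2H-pyran-2-one
Product: 5 3-methyl-2-oxo-5,6-dihydro-2H-pyran-4-yl trifluoromethanesulfonate
Conditions: Tf2O, Et3N, CH2Cl2, −78 to 0 °C
Reagents that add atoms: trifluoromethanesulfonic anhydride, O=S(=O)(OS(=O)(=O)C(F)(F)F)C(F)(F)F
Why: O-sulfonylation of the vinylogous acid gives the enol triflate, whose alkene geometry is fixed by the ring.

Step 3
Reactants: 5 3-methyl-2-oxo-5,6-dihydro-2H-pyran-4-yl trifluoromethanesulfonate
Product: 6 3,4-dimethyl-5,6-dihydro-2H-pyran-2-one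
Conditions: MeMgBr, Fe(acac)3 (5 mol %), THF/NMP, −30 °C
Reagents that add atoms: methylmagnesium bromide, C[Mg]Br
Why: Iron-catalysed Kumada-type cross-coupling of a beta-triflyloxy enoate with MeMgBr outruns carbonyl addition at low temperature and replaces the triflate with retention, giving the tetrasubstituted alkene locked cis in the ring.

Step 4
Reactants: 6 3,4-dimethyl-5,6-dihydro-2H-pyran-2-one
Product: 7 3,4-dimethyl-5,6-dihydro-2H-pyran-2-ol
Conditions: i-Bu2AlH (1.1 equiv), CH2Cl2, −78 °C; aq. potassium sodium tartrate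
Reagents that add atoms: none
Why: Half-reduction of the lactone by i-Bu2AlH at low temperature (1,2-hydride addition) stops at the aluminium hemiacetal, which gives the lactol on work-up.

Step 5
Reactants: 7 3,4-dimethyl-5,6-dihydro-2H-pyran-2-ol
Product: 9 (3Z)-3,4-dimethylhexa-3,5-dien-1-ol, via (2Z)-5-hydroxy-2,3-dimethylpent-2-enal 8 (not isolated)
Conditions: Ph3PCH3Br, KOt-Bu, THF, 0 °C to rt
Reagents that add atoms: methyltriphenylphosphonium bromide, C[P+](c1ccccc1)(c1ccccc1)c1ccccc1.[Br-]
Why: Wittig methylenation of the lactol through its open hydroxy-enal tautomer builds the vinyl group while the tetrasubstituted alkene keeps the Z relationship inherited from the ring.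

Step 6
Reactants: 9 (3Z)-3,4-dimethylhexa-3,5-dien-1-ol
Product: 10 tert-butyl{[(3Z)-3,4-dimethylhexa-3,5-dien-1-yl]oxy}dimethylsilane
Conditions: TBSCl, imidazole, DMF, rt
Reagents that add atoms: tert-butyldimethylsilyl chloride, CC(C)(C)[Si](C)(C)Cl
Why: Standard silylation of the primary alcohol masks the hydroxyl group from the Lewis acid of the next step.

Step 7
Reactants: 10 tert-butyl{[(3Z)-3,4-dimethylhexa-3,5-dien-1-yl]oxy}dimethylsilane; 11 acrolein
Product: 12 (1R,2S)-2-[2-(tert-butyldimethylsilyloxy)ethyl]-2,3-dimethylcyclohex-3-ene-1-carbaldehyde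
Conditions: (3aR)-1-(2-methylphenyl)-3,3-diphenyltetrahydro-1H,3H-pyrrolo[1,2-c][1,3,2]oxazaborole (20 mol %) + HNTf2 (18 mol %), 11 (3 equiv), CH2Cl2, −78 to −40 °C; Et3N quench
Reagents that add atoms: none
Why: The protonated oxazaborolidine binds acrolein at boron as the s-trans enal (formyl C–H···O contact to the ring oxygen) and lowers its LUMO, and the diene adds in a concerted but asynchronous [4+2] in which the unsubstituted terminus C3 bonds to the acrolein beta carbon C4 ahead of the C5–C6 bond, the developing positive charge being carried by the trialkyl-substituted allyl unit C2–C1–C6; this is the known oxazaborolidinium-catalysed enal Diels–Alder reaction of acyclic dienes, applied here to a diene whose reacting terminus is fully substituted, which is the demanding element. The six-membered carbocycle is closed by intermolecular cycloaddition, suprafacial on both partners, through the two new bonds C3–C4 and C5–C6. C5 is set by the catalyst: with the (R)-configured catalyst the C-phenyl group should cover the Re face of the acrolein alpha carbon, so the diene adds to its Si face and the formyl-bearing carbon becomes R. C6 is set relative to C5 by the Alder endo rule and the Z geometry of the diene: the outside methyl ends cis to the formyl group and the inside silyloxyethyl chain trans, which makes C6 S. The step needs 1,2 (ortho) regiochemistry, endo approach and one enal face: the doubly alkylated terminus (charge stabilisation and sterics both make it bond last) should secure the first, Lewis-acid catalysis at low temperature the second and the catalyst the third, while the C1 methyl raises the s-cis population needed for reaction.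

Step 8
Reactants: 12 (1R,2S)-2-[2-(tert-butyldimethylsilyloxy)ethyl]-2,3-dimethylcyclohex-3-ene-1-carbaldehyde
Product: 13 {(1R,2S)-2-[2-(tert-butyldimethylsilyloxy)ethyl]-2,3-dimethylcyclohex-3-en-1-yl}methanol
Conditions: NaBH4, MeOH, 0 °C (on the crude adduct)
Reagents that add atoms: none
Why: Borohydride 1,2-reduction of the aldehyde, run at once so that the epimerisable formyl-bearing centre C5 is secured; no new stereocentre is formed.

Step 9
Reactants: 13 {(1R,2S)-2-[2-(tert-butyldimethylsilyloxy)ethyl]-2,3-dimethylcyclohex-3-en-1-yl}methanol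
Product: 14 {(1R,2S)-2-[2-(tert-butyldimethylsilyloxy)ethyl]-2,3-dimethylcyclohex-3-en-1-yl}methyl 4-methylbenzenesulfonate
Conditions: TsCl, Et3N, DMAP (cat.), CH2Cl2, 0 °C to rt
Reagents that add atoms: 4-methylbenzenesulfonyl chloride, Cc1ccc(cc1)S(=O)(=O)Cl
Why: Tosylation of the primary alcohol installs a leaving group without touching the silyl ether or the alkene.

Step 10
Reactants: 14 {(1R,2S)-2-[2-(tert-butyldimethylsilyloxy)ethyl]-2,3-dimethylcyclohex-3-en-1-yl}methyl 4-methylbenzenesulfonate
Product: 15 tert-butyldimethyl{2-[(1S,6R)-1,2,6-trimethylcyclohex-2-en-1-yl]ethoxy}silane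
Conditions: LiEt3BH, THF, 0 to 65 °C
Reagents that add atoms: none
Why: SN2 hydride displacement of the primary tosylate by LiEt3BH, the reagent of choice for beta-branched sulfonates, turns CH2OTs into the C5 methyl group and leaves both stereocentres untouched.

Step 11
Reactants: 15 tert-butyldimethyl{2-[(1S,6R)-1,2,6-trimethylcyclohex-2-en-1-yl]ethoxy}silane
Product: 16 2-[(1S,6R)-1,2,6-trimethylcyclohex-2-en-1-yl]ethan-1-ol
Conditions: TBAF, THF, rt
Reagents that add atoms: none
Why: Fluoride-induced desilylation, driven by Si–F bond formation, frees the primary alcohol.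

Step 12
Reactants: 16 2-[(1S,6R)-1,2,6-trimethylcyclohex-2-en-1-yl]ethan-1-ol
Product: 17 (5R,6S)-6-(2-iodoethyl)-1,5,6-trimethylcyclohex-1-ene
Conditions: I2, PPh3, imidazole, CH2Cl2, 0 °C to rt
Reagents that add atoms: iodine, II
Why: Appel-type iodination converts the primary alcohol to the iodide by SN2 displacement of the alkoxyphosphonium ion.

Step 13
Reactants: 17 (5R,6S)-6-(2-iodoethyl)-1,5,6-trimethylcyclohex-1-ene
Product: 18 (5R,6S)-6-(but-3-yn-1-yl)-1,5,6-trimethylcyclohex-1-ene
Conditions: LiC≡CH·H2NCH2CH2NH2, DMSO, rt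
Reagents that add atoms: lithium acetylide–ethylenediamine complex (LiC≡CH·H2NCH2CH2NH2), [Li+].[C-]#C.NCCN
Why: SN2 alkylation of lithium acetylide in DMSO is a standard route from primary iodides to terminal alkynes, and the quaternary carbon sits two atoms away from the reacting carbon.

Step 14
Reactants: 18 (5R,6S)-6-(but-3-yn-1-yl)-1,5,6-trimethylcyclohex-1-ene
Product: 20 (5R,6S)-6-[(3E)-4-iodo-3-methylbut-3-en-1-yl]-1,5,6-trimethylcyclohex-1-ene, via the (E)-alkenyldimethylalane 19 (not isolated)
Conditions: Me3Al, Cp2ZrCl2 (25 mol %), CH2Cl2, 0 °C to rt; then I2, THF, −30 to 0 °C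
Reagents that add atoms: trimethylaluminium, C[Al](C)C; iodine, II
Why: Zirconium-catalysed carboalumination (Negishi methylalumination) adds CH3 and Al syn with Al at the terminal carbon, and iodinolysis of the alkenyl–Al bond with retention gives the E iodide, fixing the C9=C10 geometry.

Step 15
Reactants: 20 (5R,6S)-6-[(3E)-4-iodo-3-methylbut-3-en-1-yl]-1,5,6-trimethylcyclohex-1-ene; 21 (4-bromobut-1-yn-1-yl)trimethylsilane
Product: 24 trimethyl{(5E)-6-methyl-8-[(1S,6R)-1,2,6-trimethylcyclohex-2-en-1-yl]oct-5-en-1-yn-1-yl}silane, via [4-(trimethylsilyl)but-3-yn-1-yl]magnesium bromide 22 (not isolated), via [4-(trimethylsilyl)but-3-yn-1-yl]zinc bromide 23 (not isolated)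
Conditions: 21, Mg, THF, reflux; ZnBr2, THF, 0 °C; then 20, Pd(PPh3)4 (5 mol %), THF, rt
Reagents that add atoms: none
Why: Negishi cross-coupling on zerovalent palladium (oxidative addition, transmetalation, reductive elimination) joins the alkenyl iodide to the homopropargylic zinc reagent at C10–C11 with retention of the E geometry, the silyl cap protecting the alkyne.

Step 16
Reactants: 24 trimethyl{(5E)-6-methyl-8-[(1S,6R)-1,2,6-trimethylcyclohex-2-en-1-yl]oct-5-en-1-yn-1-yl}silane
Product: 25 (5R,6S)-1,5,6-trimethyl-6-[(3E)-3-methyloct-3-en-7-yn-1-yl]cyclohex-1-ene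
Conditions: K2CO3 (cat.), MeOH, rt
Reagents that add atoms: none
Why: Base-catalysed methanolysis of the alkynyl–silicon bond (protodesilylation) uncovers the terminal alkyne.

Step 17
Reactants: 25 (5R,6S)-1,5,6-trimethyl-6-[(3E)-3-methyloct-3-en-7-yn-1-yl]cyclohex-1-ene; 2 formaldehyde (as paraformaldehyde)
Product: 28 (2E,6E)-3,7-dimethyl-9-[(1S,6R)-1,2,6-trimethylcyclohex-2-en-1-yl]nona-2,6-dien-1-ol, via the (1E,5E)-dienyldimethylalane 26 (not isolated), via its lithium butylalanate 27 (not isolated)
Conditions: Me3Al, Cp2ZrCl2 (25 mol %), CH2Cl2, rt; evaporate; n-BuLi, THF/hexane, −78 °C; (CH2O)n, −78 °C to rt; aq. work-up at 0 °C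
Reagents that add atoms: trimethylaluminium, C[Al](C)C
Why: A second syn methylalumination sets the E geometry at C13=C14, and the derived lithium alanate transfers its alkenyl group to formaldehyde with retention to give the allylic alcohol directly.

Step 18
Reactants: 28 (2E,6E)-3,7-dimethyl-9-[(1S,6R)-1,2,6-trimethylcyclohex-2-en-1-yl]nona-2,6-dien-1-ol
Product: 29 (5R,6S)-6-[(3E,7E)-9-bromo-3,7-dimethylnona-3,7-dien-1-yl]-1,5,6-trimethylcyclohex-1-ene
Conditions: CBr4, PPh3, CH2Cl2, 0 °C; used at once
Reagents that add atoms: carbon tetrabromide, BrC(Br)(Br)Br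
Why: Appel bromination converts the primary allylic alcohol to the bromide by SN2 under neutral conditions, without allylic transposition at low temperature.

Step 19
Reactants: 30 hypotaurine (2-aminoethane-1-sulfinic acid)
Product: 31 sodium 2-[(tert-butoxycarbonyl)amino]ethane-1-sulfinate
Conditions: NaOH (1 equiv), Boc2O, H2O/1,4-dioxane, 0 °C to rt; lyophilise
Reagents that add atoms: di-tert-butyl dicarbonate, CC(C)(C)OC(=O)OC(=O)OC(C)(C)C; sodium hydroxide, [Na+].[OH-]
Why: N-acylation of the amino sulfinate with Boc2O (carbamate formation) in aqueous base gives the N-protected sulfinate salt with sulfur left as the nucleophilic site.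

Step 20
Reactants: 29 (5R,6S)-6-[(3E,7E)-9-bromo-3,7-dimethylnona-3,7-dien-1-yl]-1,5,6-trimethylcyclohex-1-ene; 31 sodium 2-[(tert-butoxycarbonyl)amino]ethane-1-sulfinate
Product: 32 tert-butyl N-[2-({(2E,6E)-3,7-dimethyl-9-[(1S,6R)-1,2,6-trimethylcyclohex-2-en-1-yl]nona-2,6-dien-1-yl}sulfonyl)ethyl]carbamate
Conditions: DMF, 0 °C to rt
Reagents that add atoms: none
Why: S-alkylation of the sulfinate anion by the primary allylic bromide (SN2 at the soft sulfur terminus of the ambident anion) gives the allylic sulfone with the E alkene preserved.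

Step 21
Reactants: 32 tert-butyl N-[2-({(2E,6E)-3,7-dimethyl-9-[(1S,6R)-1,2,6-trimethylcyclohex-2-en-1-yl]nona-2,6-dien-1-yl}sulfonyl)ethyl]carbamate
Product: 34 2-({(2E,6E)-3,7-dimethyl-9-[(1S,6R)-1,2,6-trimethylcyclohex-2-en-1-yl]nona-2,6-dien-1-yl}sulfonyl)ethan-1-amine, via the trimethylsilyl carbamate 33 (not isolated)
Conditions: TMSOTf, 2,6-lutidine, CH2Cl2, 0 °C; then MeOH; aq. NaHCO3 work-up
Reagents that add atoms: none
Why: Silyl triflate-mediated Boc cleavage (tert-butyl carbamate to silyl carbamate, then methanolysis and decarboxylation) removes the carbamate under buffered conditions that spare the acid-sensitive trisubstituted alkenes.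

Step 22
Reactants: 34 2-({(2E,6E)-3,7-dimethyl-9-[(1S,6R)-1,2,6-trimethylcyclohex-2-en-1-yl]nona-2,6-dien-1-yl}sulfonyl)ethan-1-amine
Product: 36 agelasidine C, via agelasidine C hydrochloride 35 (not isolated)
Conditions: 1H-pyrazole-1-carboxamidine hydrochloride, i-Pr2NEt, DMF, rt; then cold 1 M NaOH, CHCl3/i-PrOH extraction
Reagents that add atoms: 1H-pyrazole-1-carboxamidine hydrochloride, Cl.NC(=N)n1cccn1
Why: Amidine transfer from the pyrazole carboxamidine to the primary amine (addition–elimination guanylation) gives the guanidinium salt, which dilute hydroxide converts to the free base.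

**Compound list**

1 | ethyl 2-methyl-3-oxobutanoate | CCOC(=O)C(C)C(C)=O | starting material
2 | formaldehyde | C=O | starting material
3 | ethyl 5-hydroxy-2-methyl-3-oxopentanoate | CCOC(=O)C(C)C(=O)CCO | intermediate (not isolated)
4 | 4-hydroxy-3-methyl-5,6-dihydro-2H-pyran-2-one | CC1=C(O)CCOC1=O | intermediate
5 | 3-methyl-2-oxo-5,6-dihydro-2H-pyran-4-yl trifluoromethanesulfonate | CC1=C(OS(=O)(=O)C(F)(F)F)CCOC1=O | intermediate
6 | 3,4-dimethyl-5,6-dihydro-2H-pyran-2-one | CC1=C(C)CCOC1=O | intermediate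
7 | 3,4-dimethyl-5,6-dihydro-2H-pyran-2-ol | CC1=C(C)CCOC1O | intermediate
8 | (2Z)-5-hydroxy-2,3-dimethylpent-2-enal | O=C/C(C)=C(C)\CCO | intermediate (not isolated)
9 | (3Z)-3,4-dimethylhexa-3,5-dien-1-ol | C=C/C(C)=C(C)\CCO | intermediate
10 | tert-butyl{[(3Z)-3,4-dimethylhexa-3,5-dien-1-yl]oxy}dimethylsilane | C=C/C(C)=C(C)\CCO[Si](C)(C)C(C)(C)C | intermediate
11 | acrolein (prop-2-enal) | C=CC=O | starting material
12 | (1R,2S)-2-[2-(tert-butyldimethylsilyloxy)ethyl]-2,3-dimethylcyclohex-3-ene-1-carbaldehyde | CC1=CCC[C@@H](C=O)[C@]1(C)CCO[Si](C)(C)C(C)(C)C | intermediate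
13 | {(1R,2S)-2-[2-(tert-butyldimethylsilyloxy)ethyl]-2,3-dimethylcyclohex-3-en-1-yl}methanol | CC1=CCC[C@@H](CO)[C@]1(C)CCO[Si](C)(C)C(C)(C)C | intermediate
14 | {(1R,2S)-2-[2-(tert-butyldimethylsilyloxy)ethyl]-2,3-dimethylcyclohex-3-en-1-yl}methyl 4-methylbenzenesulfonate | CC1=CCC[C@@H](COS(=O)(=O)c2ccc(C)cc2)[C@]1(C)CCO[Si](C)(C)C(C)(C)C | intermediate
15 | tert-butyldimethyl{2-[(1S,6R)-1,2,6-trimethylcyclohex-2-en-1-yl]ethoxy}silane | CC1=CCC[C@@H](C)[C@]1(C)CCO[Si](C)(C)C(C)(C)C | intermediate
16 | 2-[(1S,6R)-1,2,6-trimethylcyclohex-2-en-1-yl]ethan-1-ol | CC1=CCC[C@@H](C)[C@]1(C)CCO | intermediate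
17 | (5R,6S)-6-(2-iodoethyl)-1,5,6-trimethylcyclohex-1-ene | CC1=CCC[C@@H](C)[C@]1(C)CCI | intermediate
18 | (5R,6S)-6-(but-3-yn-1-yl)-1,5,6-trimethylcyclohex-1-ene | CC1=CCC[C@@H](C)[C@]1(C)CCC#C | intermediate
19 | dimethyl{(1E)-2-methyl-4-[(1S,6R)-1,2,6-trimethylcyclohex-2-en-1-yl]but-1-en-1-yl}alumane | CC1=CCC[C@@H](C)[C@]1(C)CC/C(C)=C/[Al](C)C | intermediate (not isolated)
20 | (5R,6S)-6-[(3E)-4-iodo-3-methylbut-3-en-1-yl]-1,5,6-trimethylcyclohex-1-ene | CC1=CCC[C@@H](C)[C@]1(C)CC/C(C)=C/I | intermediate
21 | (4-bromobut-1-yn-1-yl)trimethylsilane | C[Si](C)(C)C#CCCBr | starting material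
22 | [4-(trimethylsilyl)but-3-yn-1-yl]magnesium bromide | C[Si](C)(C)C#CCC[Mg]Br | intermediate (not isolated)
23 | [4-(trimethylsilyl)but-3-yn-1-yl]zinc bromide | C[Si](C)(C)C#CCC[Zn]Br | intermediate (not isolated)
24 | trimethyl{(5E)-6-methyl-8-[(1S,6R)-1,2,6-trimethylcyclohex-2-en-1-yl]oct-5-en-1-yn-1-yl}silane | CC1=CCC[C@@H](C)[C@]1(C)CC/C(C)=C/CCC#C[Si](C)(C)C | intermediate
25 | (5R,6S)-1,5,6-trimethyl-6-[(3E)-3-methyloct-3-en-7-yn-1-yl]cyclohex-1-ene | CC1=CCC[C@@H](C)[C@]1(C)CC/C(C)=C/CCC#C | intermediate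
26 | {(1E,5E)-2,6-dimethyl-8-[(1S,6R)-1,2,6-trimethylcyclohex-2-en-1-yl]octa-1,5-dien-1-yl}dimethylalumane | CC1=CCC[C@@H](C)[C@]1(C)CC/C(C)=C/CC/C(C)=C/[Al](C)C | intermediate (not isolated)
27 | lithium butyl{(1E,5E)-2,6-dimethyl-8-[(1S,6R)-1,2,6-trimethylcyclohex-2-en-1-yl]octa-1,5-dien-1-yl}dimethylalanate | CC1=CCC[C@@H](C)[C@]1(C)CC/C(C)=C/CC/C(C)=C/[Al-](C)(C)CCCC.[Li+] | intermediate (not isolated)
28 | (2E,6E)-3,7-dimethyl-9-[(1S,6R)-1,2,6-trimethylcyclohex-2-en-1-yl]nona-2,6-dien-1-ol | CC1=CCC[C@@H](C)[C@]1(C)CC/C(C)=C/CC/C(C)=C/CO | intermediate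
29 | (5R,6S)-6-[(3E,7E)-9-bromo-3,7-dimethylnona-3,7-dien-1-yl]-1,5,6-trimethylcyclohex-1-ene | CC1=CCC[C@@H](C)[C@]1(C)CC/C(C)=C/CC/C(C)=C/CBr | intermediate
30 | hypotaurine (2-aminoethane-1-sulfinic acid) | NCCS(=O)O | starting material
31 | sodium 2-[(tert-butoxycarbonyl)amino]ethane-1-sulfinate | CC(C)(C)OC(=O)NCCS(=O)[O-].[Na+] | intermediate
32 | tert-butyl N-[2-({(2E,6E)-3,7-dimethyl-9-[(1S,6R)-1,2,6-trimethylcyclohex-2-en-1-yl]nona-2,6-dien-1-yl}sulfonyl)ethyl]carbamate | CC1=CCC[C@@H](C)[C@]1(C)CC/C(C)=C/CC/C(C)=C/CS(=O)(=O)CCNC(=O)OC(C)(C)C | intermediate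
33 | trimethylsilyl N-[2-({(2E,6E)-3,7-dimethyl-9-[(1S,6R)-1,2,6-trimethylcyclohex-2-en-1-yl]nona-2,6-dien-1-yl}sulfonyl)ethyl]carbamate | CC1=CCC[C@@H](C)[C@]1(C)CC/C(C)=C/CC/C(C)=C/CS(=O)(=O)CCNC(=O)O[Si](C)(C)C | intermediate (not isolated)
34 | 2-({(2E,6E)-3,7-dimethyl-9-[(1S,6R)-1,2,6-trimethylcyclohex-2-en-1-yl]nona-2,6-dien-1-yl}sulfonyl)ethan-1-amine | CC1=CCC[C@@H](C)[C@]1(C)CC/C(C)=C/CC/C(C)=C/CS(=O)(=O)CCN | intermediate
35 | agelasidine C hydrochloride | CC1=CCC[C@@H](C)[C@]1(C)CC/C(C)=C/CC/C(C)=C/CS(=O)(=O)CCNC(N)=[NH2+].[Cl-] | intermediate (not isolated)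
36 | agelasidine C, 2-[2-({(2E,6E)-3,7-dimethyl-9-[(1S,6R)-1,2,6-trimethylcyclohex-2-en-1-yl]nona-2,6-dien-1-yl}sulfonyl)ethyl]guanidine | CC1=CCC[C@@H](C)[C@]1(C)CC/C(C)=C/CC/C(C)=C/CS(=O)(=O)CCN=C(N)N | target

**Step count**

Total: 22 steps. Longest linear sequence: 21 steps (steps 1–18 and 20–22, from 1 to 36); step 19 prepares the sulfinate partner.

**Steps most likely to fail**

Step 7. The cycloaddition may be slow because the inside substituent of the Z terminus disfavours the s-cis conformer. The acidic catalyst may oligomerise the electron-rich diene before it reacts. A background or stepwise pathway would erode regio-, endo- and facial control at the crowded C5–C6 bond. The fallback is stoichiometric auxiliary control of the same disconnection. It sets out from diene 10 and uses as dienophile (4S)-4-benzyl-3-(prop-2-enoyl)-1,3-oxazolidin-2-one F1, made from (4S)-4-benzyl-1,3-oxazolidin-2-one with n-BuLi and acryloyl chloride. Activation with Et2AlCl (1.4 equiv, CH2Cl2, −78 °C) gives the chelated cationic aluminium complex, a much stronger dienophile in which the benzyl group covers the Re face of the alpha carbon. The same two bonds should then form, with endo addition to the Si face, to give (4S)-4-benzyl-3-({(1R,2S)-2-[2-(tert-butyldimethylsilyloxy)ethyl]-2,3-dimethylcyclohex-3-en-1-yl}carbonyl)-1,3-oxazolidin-2-one F2. Reductive removal of the auxiliary with LiBH4 (THF/H2O, 0 °C) leads to alcohol 13, where the route is rejoined.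

Step 1. Monomeric formaldehyde may oligomerise or hydroxymethylate the dianion more than once, and lactonisation may be incomplete, so throughput at the start could be poor. The fallback forms the same C–C bond by alkylation instead of aldol addition. It sets out from 1, whose dianion is alkylated with benzyl chloromethyl ether (THF, −78 to 0 °C) to give ethyl 5-(benzyloxy)-2-methyl-3-oxopentanoate F3. Hydrogenolysis (H2, Pd/C, EtOAc) frees hydroxy keto ester 3, and the NaOH/HCl treatment closes it to lactone 4, where the route is rejoined.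

Step 10. Hydride may attack sulfur instead of the beta-branched carbon (S–O cleavage returning the alcohol), or displacement may be too slow next to the quaternary centre. The fallback replaces the ionic displacement by a radical dehalogenation. It sets out from alcohol 13, which PPh3/I2/imidazole converts to tert-butyl{2-[(1S,6R)-6-(iodomethyl)-1,2-dimethylcyclohex-2-en-1-yl]ethoxy}dimethylsilane F4. Bu3SnH with AIBN (toluene, 80 °C) then reduces the C–I bond in a radical chain to 15, where the route is rejoined.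

**Further compounds**

F1 | step 7 | (4S)-4-benzyl-3-(prop-2-enoyl)-1,3-oxazolidin-2-one | C=CC(=O)N1[C@@H](Cc2ccccc2)COC1=O
F2 | step 7 | (4S)-4-benzyl-3-({(1R,2S)-2-[2-(tert-butyldimethylsilyloxy)ethyl]-2,3-dimethylcyclohex-3-en-1-yl}carbonyl)-1,3-oxazolidin-2-one | CC1=CCC[C@@H](C(=O)N2[C@@H](Cc3ccccc3)COC2=O)[C@]1(C)CCO[Si](C)(C)C(C)(C)C
F3 | step 1 | ethyl 5-(benzyloxy)-2-methyl-3-oxopentanoate | CCOC(=O)C(C)C(=O)CCOCc1ccccc1
F4 | step 10 | tert-butyl{2-[(1S,6R)-6-(iodomethyl)-1,2-dimethylcyclohex-2-en-1-yl]ethoxy}dimethylsilane | CC1=CCC[C@@H](CI)[C@]1(C)CCO[Si](C)(C)C(C)(C)C
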